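The constant to carry is a half-life, read off the falling branch of G.

the same everywhere: Q 0.25 M

|  | X | J | remark | time |
|---|---|---|---|---|
| Friday's | 2 equiv | 0.50 equiv | the very flask that is asked about, followed so far |  |
| Tuesday's | 2 equiv | 0.25 equiv | run made earlier |  |
| flask | 2.00 equiv | 0.500 equiv |  | 20 h |

Friday's run (percent of the Q charged)

| time / min | G / % |
|---|---|
| 8.00 | 21.1 |
| 20.0 | 25.5 |
| 40.0 | 25.9 |
| 90.0 | 24.0 |

Tuesday's run (percent of the Q charged)

| time / h | G / % |
|---|---|
| 2.50 | 18.9 |
| 8.00 | 3.2 |
| 12.0 | 1.1 |
| 20.0 | 0 |

(scatter of a reading: 0.5 percentage points)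

- the numbers in the tables scatter with a standard deviation of 0.5 percentage points

* time, not beyond 20 h, at which the flask holds most G
* the amount of G, in percent of the Q charged, at that time

Tuesday's flask holds 18.9% G at 2.50 h and 3.2% at 8.00 h. So its G halves every 2.15 h, the tail half-life, the time G takes to halve on an apparent first-order fall.

Friday's flask has twice the J of Tuesday's and reads 24.0% at 90.0 min. Taken with Tuesday's half-life, its time up to 20 h holds 8.62 half-lives, which leaves 0.0611%. Tuesday's flask, counted from 2.50 h, has 8.15 half-lives and 0.0664%, and it reads 0% at 20.0 h. Both counts land under the scatter of 0.5 points, because the tail half-life is shorter than the time allowed. Friday's flask therefore has its best moment early. This reckoning places it near the highest reading, 25.9% at 40.0 min.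

The forecast says 25.8% at 0.45 h, on the grounds of “Fast rise against slow decay”. Its time is earlier than the reading chosen here.

Friday's flask gives 26.6% at 0.722 h, later than the forecast's time, by these steps:

    Q + X → G (k = 0.00240 /M/s)
    J + X → D (k = 0.0340 /M/s)
    G ⇌ L (K = 1.50, k = 0.00200 /s)
    Q + J → Z (k = 7.00 × 10⁻⁴ /M/s)
    G → E (k = 2.30 × 10⁻⁴ /s)

From 1.84% at 10.0 h, the tail half-life gives 0.0732% at 20.0 h, and the flask holds 0.0766%. The same flask with 0.800 equiv of X falls from its highest G, 8.68%, to 0.0245%, which is 8.47 halvings within the 9.30 half-lives of its 20 h. G passes into L with a half-life of 0.096 h, forward step alone, faster than into E with 0.84 h, the rate-limiting step of the tail. At 20.0 h the rate into E stands at 0.12 of the forward rate into L, and the flask holds 99.2% as E.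

The numbers in the tables were generated by integration from invented constants; noise was put on by code.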